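A small charge of free catalyst, 0.33 mM, is turning over the substrate in violet, and you need to know how far it gets by 10 min.

the same everywhere: substrate 0.10 M; free catalyst 0.33 mM

| charge | reagent | scavenger | remark | time |
|---|---|---|---|---|
| violet | 0.12 M | 0.12 M | the very flask that is asked about, followed so far |  |
| blue | 0.060 M | 0.12 M | run made earlier |  |
| flask | 0.120 M | 0.120 M |  | 10 min |

- violet (time / min: substrate / %, product / %): 0.500: 91.3, 9.6; 1.00: 81.7, 19.2; 1.50: 73.0, 26.6; 2.00: 66.0, 34.1; 2.50: 59.0, 39.5; 3.00: 53.1, 46.8
- blue (time / min: substrate / %, product / %): 1.33: 83.9, 17.0; 2.50: 72.3, 27.3; 4.00: 60.9, 39.2; 5.00: 56.1, 44.0; 6.00: 51.6, 48.2; 8.00: 45.7, 54.7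

(scatter of a reading: 0.5 percentage points)

* part of the substrate that has reacted at 10 min
* share of the unused reagent that is free and not bound as idle adduct, at 10 min

- the earlier runs do not show how much of reagent is bound; that part of a forecast is a guess

Which charge gives out first? I assume one reagent is used per product. Define the margin m as unused reagent over unused substrate, which starts at 1.20 in violet. Above one, substrate is the limiting reagent.

Which way does m drift? With equal amounts taken from both, a margin above one climbs and one below one falls. Violet's m, reckoned from the readings, rose to a reading of 1.38 at 3.00 min. Blue's fell from 0.600 to a reading of 0.116 at 8.00 min.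

What does the drift do to the rate? Take κ, the logarithmic loss of substrate per minute. In blue, κ read 0.132 min⁻¹ at first and 0.0607 min⁻¹ over the last interval. In violet, κ averaged from the start read 0.202 min⁻¹ up to 1.00 min and 0.211 min⁻¹ up to 3.00 min. Violet's m was still climbing at its last reading, so I choose to hold its κ, and my estimate for the substrate reacted at 10 min is 87.9 %. The runs give me no number for the free share.

The forecast says 88.5 % and 68 %, adding “The free share is a guess”. The flask gives 91.6 % and 99.8 %.

    catalyst intermediate C → free catalyst + product (k = 5.50 s⁻¹)
    reagent + released group ⇌ idle adduct, settled at all times (K = 6.80 L mol⁻¹)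
    catalyst intermediate B ⇌ released group + catalyst intermediate C (K = 1.30 M, k = 4.80 s⁻¹)
    free catalyst ⇌ dormant form (K = 2.10, k = 0.00470 s⁻¹)
    scavenger + released group → scavenged by-product (k = 4.70 L mol⁻¹ s⁻¹)
    reagent + catalyst intermediate A ⇌ catalyst intermediate B (K = 11.0 L mol⁻¹, k = 35.0 L mol⁻¹ s⁻¹)
    substrate + free catalyst → catalyst intermediate A (k = 50.0 L mol⁻¹ s⁻¹)

The flask runs 3.7 percentage points past my figure. Its m stands at 3.39 at 10.0 min, and 1.20 puts the reagent left after the substrate has gone at 16.7 % of its charge; at 100 min, with 0 % of the substrate left, the flask holds 16.7 % of its reagent charge. In the neighbouring flask with 0.25 M of substrate, m starts at 0.480, below one like blue, so at one reagent per product its reagent charge covers 48.0 % of the substrate. At 10.0 min that flask has reacted 44.9 %, with 6.67 % of its reagent left.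

The earlier runs and the new flask were generated by integration for an exercise; the scatter is artificial.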